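**Plan**

- Enabling feature: in the pyranone ring, C3 lies between the C4 carbonyl and C2, and C2 is bonded to O1. A carbene at C3 is therefore six atoms (C3–C4–C4a–C8a–O1–C2) from the oxygen-activated methine C–H of a sec-alkyl aryl ether.
- Retrosynthetic cuts, in order: the two O–Si bonds, C2–C3 (carbenoid C–H insertion), C3–C4 (diazoketone from the aroyl chloride), O1–C2 (Mitsunobu etherification), C1'–C2' of the side chain (epoxide opening).
- Forward: the side-chain alcohol is assembled from (S)-propylene oxide and a C5 Grignard reagent, then joined through O1–C2 to the protected bromohydroquinone aldehyde. The aldehyde is oxidised and homologated to the diazoketone, and the pyranone ring, the only ring made, closes last at C2–C3.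
- Stereochemistry: C2 comes from (S)-propylene oxide, is inverted once in the Mitsunobu step to the (R)-ether, and is carried with retention through the C–H insertion to the (R)-quaternary centre.

Key step: step 8

Remark: ring locants are those of the chroman-4-one 15 and primed locants count along its C2 side chain; the enantiomeric purity of 15 is assumed to be that of commercial (S)-propylene oxide.

**Route**

Step 1
Reactants: 1 4-bromo-2-methylbutan-2-ol
Product: 2 [(4-bromo-2-methylbutan-2-yl)oxy]triethylsilane
Conditions: TESOTf, 2,6-lutidine, CH2Cl2, −78 → 0 °C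
Reagents that add atoms: triethylsilyl trifluoromethanesulfonate, CC[Si](CC)(CC)OS(=O)(=O)C(F)(F)F
Why: O-silylation of a tertiary alcohol with a silyl triflate and a hindered pyridine base is reliable, and the primary bromide is untouched under these non-nucleophilic conditions.

Step 2
Reactants: 2 [(4-bromo-2-methylbutan-2-yl)oxy]triethylsilane; 3 (S)-2-methyloxirane [(S)-propylene oxide]
Product: 5 (2S)-6-methyl-6-(triethylsilyloxy)heptan-2-ol, via Grignard reagent 4 (not isolated)
Conditions: Mg, THF, 45 °C; then CuI (10 mol%), 3, −30 → 0 °C; H2O quench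
Reagents that add atoms: none
Why: Copper-catalysed Grignard opening of a monosubstituted epoxide proceeds by SN2 attack at the unsubstituted CH2, which forms the C1'–C2' bond without touching the C–O stereocentre of 3, so the carbinol keeps the (S) configuration.

Step 3
Reactants: 6 4-bromo-2,5-dimethoxybenzaldehyde
Product: 7 4-bromo-2,5-dihydroxybenzaldehyde
Conditions: BBr3 (3 equiv), CH2Cl2, −78 °C → rt; H2O; handled under argon and used directly
Reagents that add atoms: none
Why: Boron tribromide cleavage of aryl methyl ethers (Lewis acid-mediated demethylation) frees both phenols, and the aqueous quench hydrolyses the aryl borates and restores the formyl group.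

Step 4
Reactants: 7 4-bromo-2,5-dihydroxybenzaldehyde
Product: 8 4-bromo-2-hydroxy-5-(triisopropylsilyloxy)benzaldehyde
Conditions: TIPSCl (1.05 equiv), imidazole, DMF, 0 °C
Reagents that add atoms: chlorotri(propan-2-yl)silane, CC(C)[Si](Cl)(C(C)C)C(C)C
Why: Regioselective O-silylation is expected because the 2-OH is locked in an intramolecular hydrogen bond to the formyl oxygen and is a poor nucleophile, so the bulky silyl chloride takes the 5-OH.

Step 5
Reactants: 8 4-bromo-2-hydroxy-5-(triisopropylsilyloxy)benzaldehyde; 5 (2S)-6-methyl-6-(triethylsilyloxy)heptan-2-ol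
Product: 9 4-bromo-2-{[(2R)-6-methyl-6-(triethylsilyloxy)heptan-2-yl]oxy}-5-(triisopropylsilyloxy)benzaldehyde
Conditions: PPh3, DIAD, THF, 0 °C → rt
Reagents that add atoms: none
Why: Mitsunobu etherification of an acidic ortho-formyl phenol with a secondary alcohol goes through SN2 displacement of the alkoxyphosphonium ion, so the (S)-carbinol of 5 is inverted to the (R)-configured aryl ether.

Step 6
Reactants: 9 4-bromo-2-{[(2R)-6-methyl-6-(triethylsilyloxy)heptan-2-yl]oxy}-5-(triisopropylsilyloxy)benzaldehyde
Product: 10 4-bromo-2-{[(2R)-6-methyl-6-(triethylsilyloxy)heptan-2-yl]oxy}-5-(triisopropylsilyloxy)benzoic acid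
Conditions: NaClO2, NaH2PO4, 2-methyl-2-butene, t-BuOH/H2O, 0 °C → rt
Reagents that add atoms: sodium chlorite, [Na+].[O-]Cl=O
Why: Pinnick oxidation converts the aryl aldehyde into the acid under buffered conditions that leave both silyl ethers, the aryl bromide and the ether stereocentre untouched, the alkene scavenger removing hypochlorite before it can chlorinate the electron-rich ring.

Step 7
Reactants: 10 4-bromo-2-{[(2R)-6-methyl-6-(triethylsilyloxy)heptan-2-yl]oxy}-5-(triisopropylsilyloxy)benzoic acid; 11 (trimethylsilyl)diazomethane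
Product: 13 1-[4-bromo-2-{[(2R)-6-methyl-6-(triethylsilyloxy)heptan-2-yl]oxy}-5-(triisopropylsilyloxy)phenyl]-2-diazoethan-1-one, via aroyl chloride 12 (not isolated)
Conditions: 1-chloro-N,N,2-trimethylprop-1-en-1-amine, CH2Cl2, 0 °C → rt; concentrate; then 11 (2.5 equiv), THF/MeCN, 0 °C → rt
Reagents that add atoms: none
Why: Acylation of a diazoalkane by an acid chloride (the diazoketone-forming stage of the Arndt–Eistert sequence in its trimethylsilyldiazomethane variant) installs C3 as the diazo carbon, the acid chloride being generated with an α-chloroenamine under neutral conditions so that no HCl threatens the tertiary silyl ether.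

Step 8
Reactants: 13 1-[4-bromo-2-{[(2R)-6-methyl-6-(triethylsilyloxy)heptan-2-yl]oxy}-5-(triisopropylsilyloxy)phenyl]-2-diazoethan-1-one
Product: 14 (2R)-7-bromo-2-methyl-2-[4-methyl-4-(triethylsilyloxy)pentyl]-6-(triisopropylsilyloxy)-2,3-dihydro-4H-chromen-4-one
Conditions: Rh2(OAc)4 (2 mol%), CH2Cl2, rt, slow addition of 13 by syringe pump
Reagents that add atoms: none
Why: Rh2(OAc)4 expels N2 from 13 to give an electrophilic rhodium carbenoid at the future C3, which inserts into the ether methine C–H through a concerted three-centre transition state and so forms the C2–C3 bond. The closest known reaction type is the rhodium(II)-catalysed intramolecular C–H insertion of 2-alkoxyaryl α-diazoketones to chroman-4-ones. The pyranone ring closes by 1,6 C–H insertion, the 1,5 atom being O1, which carries no hydrogen, so the usual five-ring preference has no outlet. C2 is controlled by the substrate: insertion goes with retention, the new C–C bond taking the place of the C–H bond, so the (R)-methine of the ether becomes the (R)-quaternary centre. The step needs methine insertion to beat oxonium-ylide formation at O1 and insertion into methyl or chain C–H bonds; the methine is the only tertiary, oxygen-activated C–H within reach, the alternatives would close seven-membered rings, and O1 is a weak ylide donor because its lone pair is delocalised into the acyl-bearing arene and its saturated sec-alkyl group migrates poorly.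

Step 9
Reactants: 14 (2R)-7-bromo-2-methyl-2-[4-methyl-4-(triethylsilyloxy)pentyl]-6-(triisopropylsilyloxy)-2,3-dihydro-4H-chromen-4-one
Product: 15 (2R)-7-bromo-6-hydroxy-2-(4-hydroxy-4-methylpentyl)-2-methyl-2,3-dihydro-4H-chromen-4-one
Conditions: TBAF, AcOH (3 equiv each), THF, 0 °C → rt
Reagents that add atoms: none
Why: Fluoride-mediated desilylation cleaves the aryl triisopropylsilyl ether and the tertiary triethylsilyl ether in one operation, and the acetic acid buffer keeps phenoxide and C3-enolate formation down so that a base-triggered retro-oxa-Michael opening cannot scramble C2.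

**Compound list**

1 | 4-bromo-2-methylbutan-2-ol | CC(C)(O)CCBr | starting material
2 | [(4-bromo-2-methylbutan-2-yl)oxy]triethylsilane | CC[Si](CC)(CC)OC(C)(C)CCBr | intermediate
3 | (S)-2-methyloxirane | C[C@H]1CO1 | starting material
4 | [3-methyl-3-(triethylsilyloxy)butyl]magnesium bromide | CC[Si](CC)(CC)OC(C)(C)CC[Mg]Br | intermediate
5 | (2S)-6-methyl-6-(triethylsilyloxy)heptan-2-ol | C[C@H](O)CCCC(C)(C)O[Si](CC)(CC)CC | intermediate
6 | 4-bromo-2,5-dimethoxybenzaldehyde | COc1cc(C=O)c(OC)cc1Br | starting material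
7 | 4-bromo-2,5-dihydroxybenzaldehyde | O=Cc1cc(O)c(Br)cc1O | intermediate
8 | 4-bromo-2-hydroxy-5-(triisopropylsilyloxy)benzaldehyde | O=Cc1cc(O[Si](C(C)C)(C(C)C)C(C)C)c(Br)cc1O | intermediate
9 | 4-bromo-2-{[(2R)-6-methyl-6-(triethylsilyloxy)heptan-2-yl]oxy}-5-(triisopropylsilyloxy)benzaldehyde | CC[Si](CC)(CC)OC(C)(C)CCC[C@@H](C)Oc1cc(Br)c(O[Si](C(C)C)(C(C)C)C(C)C)cc1C=O | intermediate
10 | 4-bromo-2-{[(2R)-6-methyl-6-(triethylsilyloxy)heptan-2-yl]oxy}-5-(triisopropylsilyloxy)benzoic acid | CC[Si](CC)(CC)OC(C)(C)CCC[C@@H](C)Oc1cc(Br)c(O[Si](C(C)C)(C(C)C)C(C)C)cc1C(=O)O | intermediate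
11 | (trimethylsilyl)diazomethane | C[Si](C)(C)C=[N+]=[N-] | starting material
12 | 4-bromo-2-{[(2R)-6-methyl-6-(triethylsilyloxy)heptan-2-yl]oxy}-5-(triisopropylsilyloxy)benzoyl chloride | CC[Si](CC)(CC)OC(C)(C)CCC[C@@H](C)Oc1cc(Br)c(O[Si](C(C)C)(C(C)C)C(C)C)cc1C(Cl)=O | intermediate
13 | 1-[4-bromo-2-{[(2R)-6-methyl-6-(triethylsilyloxy)heptan-2-yl]oxy}-5-(triisopropylsilyloxy)phenyl]-2-diazoethan-1-one | CC[Si](CC)(CC)OC(C)(C)CCC[C@@H](C)Oc1cc(Br)c(O[Si](C(C)C)(C(C)C)C(C)C)cc1C(=O)C=[N+]=[N-] | intermediate
14 | (2R)-7-bromo-2-methyl-2-[4-methyl-4-(triethylsilyloxy)pentyl]-6-(triisopropylsilyloxy)-2,3-dihydro-4H-chromen-4-one | CC[Si](CC)(CC)OC(C)(C)CCC[C@]1(C)CC(=O)c2cc(O[Si](C(C)C)(C(C)C)C(C)C)c(Br)cc2O1 | intermediate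
15 | (2R)-7-bromo-6-hydroxy-2-(4-hydroxy-4-methylpentyl)-2-methyl-2,3-dihydro-4H-chromen-4-one | CC(C)(O)CCC[C@]1(C)CC(=O)c2cc(O)c(Br)cc2O1 | target

**Count**

Total steps: 9. Longest linear sequence: 7 steps (steps 1, 2, 5, 6, 7, 8, 9 from 1; the arm from 6 through steps 3 and 4 is equally long).

**Steps most likely to fail**

Step 8. The carbenoid may be diverted. Attack of the O1 lone pair would give an oxonium ylide that rearranges by a [1,2]-shift with ring contraction, insertion into methyl or chain C–H bonds may compete, and a stepwise hydride-transfer pathway would erode the retention at C2. The fallback leaves carbenoid chemistry, builds the ring by a Kabbe condensation and resolves afterwards; it sets out from 5 and 8 and comes back at 14. Alcohol 5 is oxidised (Dess–Martin periodinane, NaHCO3, CH2Cl2) to 6-methyl-6-(triethylsilyloxy)heptan-2-one F1. Aldehyde 8 is treated with MeMgBr (2.2 equiv, THF, −78 → 0 °C) to give 1-[4-bromo-2-hydroxy-5-(triisopropylsilyloxy)phenyl]ethan-1-ol F2, which MnO2 (CH2Cl2, rt) should oxidise to 1-[4-bromo-2-hydroxy-5-(triisopropylsilyloxy)phenyl]ethan-1-one F3. Heating F3 and F1 with pyrrolidine in toluene (4 Å sieves, 60 °C; aprotic medium to spare the aryl silyl ether) should give racemic 7-bromo-2-methyl-2-[4-methyl-4-(triethylsilyloxy)pentyl]-6-(triisopropylsilyloxy)-2,3-dihydro-4H-chromen-4-one F4 by enamine aldol condensation and oxa-Michael closure. Preparative chromatography on a chiral stationary phase should then separate 14 from the (2S)-enantiomer F5, which can be re-equilibrated to F4 with pyrrolidine and recycled.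

Step 7. Acylation of the diazoalkane by the hindered, electron-rich ortho-alkoxy aroyl chloride may stall, and traces of HCl would turn the diazoketone into a chloromethyl ketone or strip the tertiary silyl ether. The fallback replaces diazoalkane acylation by diazo transfer onto a methyl ketone; it sets out from 9 and comes back at 13. MeMgBr (THF, −78 °C) adds to 9 to give 1-[4-bromo-2-{[(2R)-6-methyl-6-(triethylsilyloxy)heptan-2-yl]oxy}-5-(triisopropylsilyloxy)phenyl]ethan-1-ol F6 as a mixture of carbinol epimers, which is of no consequence. Dess–Martin oxidation should give 1-[4-bromo-2-{[(2R)-6-methyl-6-(triethylsilyloxy)heptan-2-yl]oxy}-5-(triisopropylsilyloxy)phenyl]ethan-1-one F7. Enolisation with LiHMDS (THF, −78 °C) and trapping with 2,2,2-trifluoroethyl trifluoroacetate gives 1-[4-bromo-2-{[(2R)-6-methyl-6-(triethylsilyloxy)heptan-2-yl]oxy}-5-(triisopropylsilyloxy)phenyl]-4,4,4-trifluorobutane-1,3-dione F8. This is treated crude with methanesulfonyl azide, Et3N and water in MeCN (detrifluoroacetylative diazo transfer) to deliver 13.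

Step 5. The phenol is hydrogen-bonded and flanked by the formyl group, so displacement of the activated alcohol may be slow and elimination may take over, while incomplete inversion would lower the enantiomeric purity carried into the key step. The fallback separates activation from displacement in a Williamson-type alkylation; it sets out from 5 (with 8) and comes back at 9. Alcohol 5 is converted with MsCl and Et3N (CH2Cl2, 0 °C) into (2S)-6-methyl-6-(triethylsilyloxy)heptan-2-yl methanesulfonate F9 with retention. Displacement by the phenoxide of 8 (Cs2CO3, anhydrous MeCN, 60 °C) should then give 9 by SN2 inversion, the same stereochemical outcome as the Mitsunobu step.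

**Further compounds**

F1 | step 8 | 6-methyl-6-(triethylsilyloxy)heptan-2-one | CC(=O)CCCC(C)(C)O[Si](CC)(CC)CC
F2 | step 8 | 1-[4-bromo-2-hydroxy-5-(triisopropylsilyloxy)phenyl]ethan-1-ol (racemic) | CC(O)c1cc(O[Si](C(C)C)(C(C)C)C(C)C)c(Br)cc1O
F3 | step 8 | 1-[4-bromo-2-hydroxy-5-(triisopropylsilyloxy)phenyl]ethan-1-one | CC(=O)c1cc(O[Si](C(C)C)(C(C)C)C(C)C)c(Br)cc1O
F4 | step 8 | 7-bromo-2-methyl-2-[4-methyl-4-(triethylsilyloxy)pentyl]-6-(triisopropylsilyloxy)-2,3-dihydro-4H-chromen-4-one (racemic) | CC[Si](CC)(CC)OC(C)(C)CCCC1(C)CC(=O)c2cc(O[Si](C(C)C)(C(C)C)C(C)C)c(Br)cc2O1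
F5 | step 8 | (2S)-7-bromo-2-methyl-2-[4-methyl-4-(triethylsilyloxy)pentyl]-6-(triisopropylsilyloxy)-2,3-dihydro-4H-chromen-4-one | CC[Si](CC)(CC)OC(C)(C)CCC[C@@]1(C)CC(=O)c2cc(O[Si](C(C)C)(C(C)C)C(C)C)c(Br)cc2O1
F6 | step 7 | 1-[4-bromo-2-{[(2R)-6-methyl-6-(triethylsilyloxy)heptan-2-yl]oxy}-5-(triisopropylsilyloxy)phenyl]ethan-1-ol (carbinol epimers) | CC[Si](CC)(CC)OC(C)(C)CCC[C@@H](C)Oc1cc(Br)c(O[Si](C(C)C)(C(C)C)C(C)C)cc1C(C)O
F7 | step 7 | 1-[4-bromo-2-{[(2R)-6-methyl-6-(triethylsilyloxy)heptan-2-yl]oxy}-5-(triisopropylsilyloxy)phenyl]ethan-1-one | CC[Si](CC)(CC)OC(C)(C)CCC[C@@H](C)Oc1cc(Br)c(O[Si](C(C)C)(C(C)C)C(C)C)cc1C(C)=O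
F8 | step 7 | 1-[4-bromo-2-{[(2R)-6-methyl-6-(triethylsilyloxy)heptan-2-yl]oxy}-5-(triisopropylsilyloxy)phenyl]-4,4,4-trifluorobutane-1,3-dione | CC[Si](CC)(CC)OC(C)(C)CCC[C@@H](C)Oc1cc(Br)c(O[Si](C(C)C)(C(C)C)C(C)C)cc1C(=O)CC(=O)C(F)(F)F
F9 | step 5 | (2S)-6-methyl-6-(triethylsilyloxy)heptan-2-yl methanesulfonate | C[C@H](OS(C)(=O)=O)CCCC(C)(C)O[Si](CC)(CC)CC
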